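The numbers in the tables are calculated for an exercise; noise was put on by code.

To set the initiator loading we first want the length of the chains in this flask at the asked time if every initiator begins one chain, and that length is the zero of our scale.

common to all: free monomer 0.10 M; initiator 5 mol%
- south-west: protic impurity 0.050 M; the very flask that is asked about, followed so far
- flask: protic impurity 0.0500 M; time 30 min

- south-west (time / min: monomer in chains / %, free monomer / %): 1.50: 1.5, 71.0; 3.00: 2.6, 59.3; 5.00: 4.9, 51.4; 6.00: 6.0, 48.1; 8.00: 8.2, 44.1; 10.0: 10.4, 39.8

(standard deviation of a reading: 0.3 percentage points)

- the average divides the monomer in chains by the number of chains begun, living and dead together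
- the earlier runs do not show the number of chains; that part of a forecast is a guess

1. average number of monomer units in a chain (chains begun, living or dead) at 30 min
2. part of the free monomer that has reacted at 30 min

In the south-west run, which is this flask followed so far, the free monomer lost outside the chains stands at 49.8 % by 10.0 min, level with the protic impurity's share of the charge, so we count 50.0 % of the free monomer as open to chains. This is our own bracket. If growth keeps its pace since 5.00 min, monomer in chains reaches 32.4 % at 30 min, and if it slows in step with what remains of that budget, 27.3 %. So we estimate c between 77.3 % and 82.4 %. Were every initiator to begin one chain, the upper figure would give 6.48 units per chain. This floor length, monomer in chains per initiator charged, falls to 5.46 on the lower figure. The readings show no number of chains, so we have no bound on length from above.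

The forecast gives 79 % reacted, inside our bracket, and a length of 6.3, inside the range of the floor, adding “Slow initiation would raise this”.

The flask gives a length of 15.7 and 82.1 % reacted.

    protic impurity + free monomer → quenched substrate (k = 0.108 M⁻¹ s⁻¹)
    2 initiator → spent initiator (k = 0.136 M⁻¹ s⁻¹)
    free monomer + living end → monomer in chains + living end, rate k3*[living end]*[free monomer] (k = 0.342 M⁻¹ s⁻¹)
    free monomer + initiator → living end + monomer in chains (k = 0.0136 M⁻¹ s⁻¹)

The reacted share stands inside our bracket, but the length is 2.42 times the floor length, and this flask's own monomer in chains, 32.2 %, puts the chains begun at 41.0 % of the initiator charged, the initiator efficiency. At 30 min this flask still holds 16.5 % of its initiator, and its spent initiator accounts for 42.4 % of that charge. On the neighbour charged with 2 mol% of initiator, the same reckoning from its own monomer in chains gives a floor length of 9.92 against 18.1, an efficiency of 54.8 %, and its spent initiator accounts for 23.5 % of its charge.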